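**Retrosynthetic overview**

1. The enone is carried as a β‑methoxy ketone: target ⇐ acid‑induced loss of MeOH from a 2,2‑disubstituted 4,5‑dimethoxycyclohexanone.
2. That cyclohexanone ⇐ one‑carbon ring expansion of a 1‑alkenylcyclopentanol (masked as a spiro‑lactol): alkoxy‑radical C–C scission and 6‑exo re‑closure onto an ene‑1,4‑dione, a net 1,2‑alkyl shift that forms C5–C6, the quaternary centre and the CH(Me) centre.
3. Spiro‑lactol ⇐ 3,4‑dimethoxyphenyllithium (from catechol) + spiro‑butenolide ⇐ C2‑symmetric (3S,4S)‑3,4‑dimethoxycyclopentanone + propynyl‑MgBr + allyl‑MgBr + CO2 in one flask.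
4. The C2‑symmetric ketone ⇐ (S)‑4‑hydroxycyclopent‑2‑enone by O‑methylation and trans oxa‑Michael addition of MeOH; it supplies the C4 stereocentre.
5. Ring order: five‑membered carbocycle (bought) → temporary spiro‑dihydrofuran → six‑membered carbocycle by ring expansion; the arene is bought as catechol.

Assumption: (S)‑4‑hydroxycyclopent‑2‑en‑1‑one is a catalogue compound and is bought in ≥98% ee.

**Route**

Step 1
Reactants: 1 (S)‑4‑hydroxycyclopent‑2‑en‑1‑one
Product: 2 (S)‑4‑methoxycyclopent‑2‑en‑1‑one
Conditions: MeI (5 equiv), Ag2O (1.5 equiv), 4 Å MS, CH2Cl2, 23 °C, dark, 16 h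
Reagents that add atoms: iodomethane, CI
Why: Purdie‑type O‑methylation under non‑basic conditions avoids β‑elimination and racemisation of the base‑sensitive 4‑oxy‑cyclopentenone; the stereocentre is not touched.

Step 2
Reactants: 2 (S)‑4‑methoxycyclopent‑2‑en‑1‑one
Product: 3 (3S,4S)‑3,4‑dimethoxycyclopentan‑1‑one
Conditions: MeOH (solvent), PMe3 (10 mol%), 0 °C, 3 h; AcOH quench, cold concentration
Reagents that add atoms: methanol, CO
Why: Phosphine‑catalysed oxa‑Michael addition (hydroalkoxylation) under kinetic control delivers methoxide to C3 anti to the C4 methoxy group, giving the trans, C2‑symmetric ketone whose symmetry later makes both carbonyl faces and both ring C–C cleavage modes equivalent.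

Step 3
Reactants: 3 (3S,4S)‑3,4‑dimethoxycyclopentan‑1‑one; 4 prop‑1‑yn‑1‑ylmagnesium bromide; 5 allylmagnesium bromide; 6 carbon dioxide
Product: 9 (7S,8S)‑7,8‑dimethoxy‑3‑methyl‑4‑(prop‑2‑en‑1‑yl)‑1‑oxaspiro[4.4]non‑3‑en‑2‑one, via bromomagnesium propargylic alkoxide 7 (not isolated), via cyclic alkenylmagnesium alkoxide 8 (not isolated)
Conditions: 4 (1.1 equiv), THF, −40 → 0 °C; then 5 (3 equiv), THF–toluene, 65 °C, 12 h; then CO2 (1 atm), −20 → 23 °C; then 1 M HCl
Reagents that add atoms: none
Why: Alkynyl Grignard 1,2‑addition (no carbinol stereoisomers, the two carbonyl faces being homotopic) is followed by alkoxide‑directed anti‑carbomagnesiation, which puts allyl on the alkyne carbon next to the carbinol and Mg on the methyl‑bearing carbon in a five‑membered O–Mg chelate; carboxylation with retention and lactonisation fix the tetrasubstituted alkene geometry in the butenolide.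

Step 4
Reactants: 10 catechol (benzene‑1,2‑diol)
Product: 11 1,2‑dimethoxybenzene
Conditions: MeI (2.5 equiv), K2CO3 (3 equiv), acetone, reflux, 12 h
Reagents that add atoms: iodomethane, CI
Why: Williamson ether synthesis on both phenols; no stereocentre.

Step 5
Reactants: 11 1,2‑dimethoxybenzene
Product: 12 4‑bromo‑1,2‑dimethoxybenzene
Conditions: NBS (1.05 equiv), MeCN, 0 → 23 °C, 2 h
Reagents that add atoms: N‑bromosuccinimide, O=C1CCC(=O)N1Br
Why: Electrophilic aromatic bromination goes para to a methoxy group, giving the 3,4‑dimethoxyphenyl pattern; no stereocentre.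

Step 6
Reactants: 12 4‑bromo‑1,2‑dimethoxybenzene; 9 (7S,8S)‑7,8‑dimethoxy‑3‑methyl‑4‑(prop‑2‑en‑1‑yl)‑1‑oxaspiro[4.4]non‑3‑en‑2‑one
Product: 14 (7S,8S)‑2‑(3,4‑dimethoxyphenyl)‑7,8‑dimethoxy‑3‑methyl‑4‑(prop‑2‑en‑1‑yl)‑1‑oxaspiro[4.4]non‑3‑en‑2‑ol (both C2 epimers), via (3,4‑dimethoxyphenyl)lithium 13 (not isolated)
Conditions: 12, n‑BuLi (1.05 equiv), THF, −78 °C, 20 min; then 9, −78 °C, 1 h; sat. NH4Cl at −78 °C
Reagents that add atoms: none
Why: Bromine–lithium exchange and mono‑addition of the aryllithium to the lactone carbonyl give a lithium lactolate that is stable at −78 °C (the fully substituted β‑carbon blocks 1,4‑addition); the new anomeric centre equilibrates through the open form and is of no consequence.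

Step 7
Reactants: 14 (7S,8S)‑2‑(3,4‑dimethoxyphenyl)‑7,8‑dimethoxy‑3‑methyl‑4‑(prop‑2‑en‑1‑yl)‑1‑oxaspiro[4.4]non‑3‑en‑2‑ol
Product: 17 (4S,6S)‑6‑[(2R)‑1‑(3,4‑dimethoxyphenyl)‑1‑oxopropan‑2‑yl]‑4‑methoxy‑6‑(prop‑2‑en‑1‑yl)cyclohex‑2‑en‑1‑one, via open‑chain hydroxy enedione 15 (not isolated), via ring‑expanded dimethoxy ketone 16 (not isolated)
Conditions: [Ir(dF(CF3)ppy)2(5,5'‑d(CF3)bpy)]PF6 (2 mol%), tetrabutylammonium 3,3'‑bis(2,4,6‑triisopropylphenyl)‑1,1'‑binaphthyl‑2,2'‑diyl phosphate (20 mol%, whichever enantiomer leads to the 2R side chain), PhCF3 (0.02 M), 450 nm LEDs, 25 °C, Ar, 24 h; then CSA (0.3 equiv), CH2Cl2, 23 °C, 2 h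
Reagents that add atoms: none
Why: Proposed new method: the lactol equilibrates with the (Z)‑γ‑hydroxy ene‑dione 15, and the excited trivalent iridium photocatalyst with the phosphate base removes H• from the tertiary O–H by proton‑coupled electron transfer (if the veratryl lactol is oxidised first, its oxyl radical opens to the same tertiary alkoxy radical); β‑scission of a ring C–C bond gives a primary alkyl radical tethered to an ene‑1,4‑dione (no vinyl radical can form, and the two possible ring cleavages give the same radical because the ring is C2‑symmetric); 6‑exo‑trig Giese closure onto the allyl‑bearing alkene carbon (β to the aroyl group) forms C5–C6 and the quaternary centre through a chair transition state with both OMe groups and the s‑cis ene‑dione arm equatorial and allyl axial, which places the side chain cis to the C4 methoxy group (6S); divalent iridium reduces the α‑aroyl radical and the chiral phosphoric acid formed in the first event protonates the enol(ate) within the ion pair to set (R) at the CH(Me) carbon (the phosphate enantiomer that does so is chosen by trial); CSA then eliminates the β‑methoxy group (only C2 of the ring ketone is enolisable, and the hindered CH(Me) centre is not epimerised) to reveal the enone; the net change is a one‑carbon ring expansion by a formal 1,2‑alkyl shift; closest known reaction types are the photocatalytic PCET ring expansion of 1‑alkenylcycloalkanols (alkoxy‑radical β‑scission and recyclisation) and phosphoric‑acid‑controlled enantioselective protonation after radical conjugate addition, neither shown for a tetrasubstituted ene‑dione acceptor, for an all‑carbon quaternary centre, or with a lactol as the masked carbinol.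

**Compound list**

1 | (S)‑4‑hydroxycyclopent‑2‑en‑1‑one | O=C1C[C@H](O)C=C1 | starting material
2 | (S)‑4‑methoxycyclopent‑2‑en‑1‑one | O=C1C[C@H](OC)C=C1 | intermediate
3 | (3S,4S)‑3,4‑dimethoxycyclopentan‑1‑one | O=C1C[C@H](OC)[C@@H](OC)C1 | intermediate
4 | prop‑1‑yn‑1‑ylmagnesium bromide | CC#C[Mg]Br | starting material
5 | allylmagnesium bromide | C=CC[Mg]Br | starting material
6 | carbon dioxide | O=C=O | starting material
7 | bromomagnesium (3S,4S)‑3,4‑dimethoxy‑1‑(prop‑1‑yn‑1‑yl)cyclopentan‑1‑olate | CC#CC1(O[Mg]Br)C[C@H](OC)[C@@H](OC)C1 | intermediate (not isolated)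
8 | (7S,8S)‑7,8‑dimethoxy‑3‑methyl‑4‑(prop‑2‑en‑1‑yl)‑1‑oxa‑2‑magnesaspiro[4.4]non‑3‑ene (cyclic alkenylmagnesium alkoxide, allyl and methyl cis) | C=CCC1=C(C)[Mg]OC12C[C@H](OC)[C@@H](OC)C2 | intermediate (not isolated)
9 | (7S,8S)‑7,8‑dimethoxy‑3‑methyl‑4‑(prop‑2‑en‑1‑yl)‑1‑oxaspiro[4.4]non‑3‑en‑2‑one | C=CCC1=C(C)C(=O)OC12C[C@H](OC)[C@@H](OC)C2 | intermediate
10 | catechol (benzene‑1,2‑diol) | Oc1ccccc1O | starting material
11 | 1,2‑dimethoxybenzene | COc1ccccc1OC | intermediate
12 | 4‑bromo‑1,2‑dimethoxybenzene | COc1ccc(Br)cc1OC | intermediate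
13 | (3,4‑dimethoxyphenyl)lithium | [Li]c1ccc(OC)c(OC)c1 | intermediate (not isolated)
14 | (7S,8S)‑2‑(3,4‑dimethoxyphenyl)‑7,8‑dimethoxy‑3‑methyl‑4‑(prop‑2‑en‑1‑yl)‑1‑oxaspiro[4.4]non‑3‑en‑2‑ol, both C2 epimers | C=CCC1=C(C)C(O)(c3ccc(OC)c(OC)c3)OC12C[C@H](OC)[C@@H](OC)C2 | intermediate
15 | (2Z)‑1‑(3,4‑dimethoxyphenyl)‑3‑[(3S,4S)‑1‑hydroxy‑3,4‑dimethoxycyclopentyl]‑2‑methylhexa‑2,5‑dien‑1‑one | C=CC\C(=C(/C)C(=O)c1ccc(OC)c(OC)c1)C2(O)C[C@H](OC)[C@@H](OC)C2 | intermediate (not isolated)
16 | (2S,4S,5S)‑2‑[(2R)‑1‑(3,4‑dimethoxyphenyl)‑1‑oxopropan‑2‑yl]‑4,5‑dimethoxy‑2‑(prop‑2‑en‑1‑yl)cyclohexan‑1‑one | C=CC[C@@]1([C@@H](C)C(=O)c2ccc(OC)c(OC)c2)C[C@H](OC)[C@@H](OC)CC1=O | intermediate (not isolated)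
17 | (4S,6S)‑6‑[(2R)‑1‑(3,4‑dimethoxyphenyl)‑1‑oxopropan‑2‑yl]‑4‑methoxy‑6‑(prop‑2‑en‑1‑yl)cyclohex‑2‑en‑1‑one | C=CC[C@@]1([C@@H](C)C(=O)c2ccc(OC)c(OC)c2)C[C@H](OC)C=CC1=O | target

**Step count and risks**

Total step count: 7. Longest linear sequence: 5 steps (1 → 2 → 3 → 9 → 14 → 17).

The three steps most likely to fail are steps 7, 3 and 2.

Step 7 (the proposed new step). The risks are 7‑endo closure or premature reduction of the primary radical, modest control at the quaternary centre, and unverified induction at the CH(Me) carbon. Comparing the two phosphate enantiomers is the first check for the last point. The fallback sets out from 14 and comes back to the route at 17. It runs the same skeletal change as a known ionic reaction, the Brønsted‑acid vinylogous α‑ketol (semipinacol) rearrangement: TsOH·H2O (20 mol%), toluene, 60 °C. The aroyl carbonyl of 15 is protonated and a ring CH2 group shifts to the allyl‑bearing carbon while the carbinol becomes the ring ketone. Both candidate migrating groups are sp3 CH2 and give the same constitution, so 16 forms and loses methanol under the same acid to give 17. The quaternary centre and the CH(Me) centre are then only substrate‑controlled, so the isomers are separated by chromatography and the CH(Me) epimer is recycled by DBU equilibration. This fallback makes no compound outside the list (F0).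

Step 3. The risks are enolisation and β‑elimination of the β‑methoxy ketone by the Grignard reagent, and slow allylmagnesiation of a tertiary, internal propargylic alkoxide. The fallback sets out from 3 and comes back at 9, and replaces the magnesium chemistry by known ynoate–cuprate chemistry. Lithium ethyl propiolate (ethyl propiolate, LiN(SiMe3)2, THF, −78 °C) adds to 3 to give ethyl 3‑[(3S,4S)‑1‑hydroxy‑3,4‑dimethoxycyclopentyl]prop‑2‑ynoate F3. Syn‑carbocupration with an allylcopper reagent (allylmagnesium bromide, CuBr·SMe2, THF, −78 °C) puts allyl on the carbinol‑bearing carbon. Trapping the α‑cuprio ester with MeI (DMPU, −78 → 0 °C) gives the alkoxide of ethyl (2Z)‑3‑[(3S,4S)‑1‑hydroxy‑3,4‑dimethoxycyclopentyl]‑2‑methylhexa‑2,5‑dienoate F4, which lactonises on warming to 9.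

Step 2. The risks are an incomplete oxa‑Michael equilibrium and loss of enantiopurity through the meso cis adduct. The fallback sets out from 2 and comes back at 3, and installs the second oxygen stereospecifically. Weitz–Scheffer epoxidation (30% H2O2, NaOH cat., MeOH, −20 °C) anti to the methoxy group gives (1R,4S,5R)‑4‑methoxy‑6‑oxabicyclo[3.1.0]hexan‑2‑one F1. Organoselenium‑mediated reductive opening at the α‑carbon (PhSeSePh, NaBH4, EtOH, AcOH) gives (3S,4S)‑3‑hydroxy‑4‑methoxycyclopentan‑1‑one F2 with the C3–O bond untouched. Methylation as in step 1 (MeI, Ag2O) gives 3.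

**Further compounds**

F1 | step 2 | (1R,4S,5R)‑4‑methoxy‑6‑oxabicyclo[3.1.0]hexan‑2‑one | O=C1C[C@H](OC)[C@@H](O2)[C@@H]21
F2 | step 2 | (3S,4S)‑3‑hydroxy‑4‑methoxycyclopentan‑1‑one | O=C1C[C@H](OC)[C@@H](O)C1
F3 | step 3 | ethyl 3‑[(3S,4S)‑1‑hydroxy‑3,4‑dimethoxycyclopentyl]prop‑2‑ynoate | CCOC(=O)C#CC1(O)C[C@H](OC)[C@@H](OC)C1
F4 | step 3 | ethyl (2Z)‑3‑[(3S,4S)‑1‑hydroxy‑3,4‑dimethoxycyclopentyl]‑2‑methylhexa‑2,5‑dienoate | C=CC\C(=C(/C)C(=O)OCC)C1(O)C[C@H](OC)[C@@H](OC)C1
F0 | step 7 | none | none
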